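**Retrosynthetic overview**
- The key disconnection is the diaryl ether bond between the bridging oxygen and C8 of the 5,7-dihydroxycoumarin half (fragment B). The oxygen stays on fragment A, 8-hydroxy-7-methoxycoumarin.
- Fragment B is made electrophilic at C8 by C–H iodonylation of 5,7-dihydroxycoumarin. The resulting phenyliodonium phenolate serves as a quinoid carbene source for O–H insertion, so no protecting groups are needed.
- Fragment A comes from daphnetin by selective 7-O-methylation; both of its rings are bought.
- The pyranone ring of fragment B is closed first, from phloroglucinol and ethyl propiolate. No ring is formed after the coupling.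

Assumption: the SMILES holds no stereocentre and the diaryl ether axis gives no stable atropisomers, so the target is achiral and no enantioselective step is needed.

**Step 1**
Reactants: 1 daphnetin (7,8-dihydroxycoumarin)
Product: 2 8-hydroxy-7-methoxycoumarin
Conditions: MeI (1.1 equiv), NaHCO3 (1.2 equiv), DMF, 35 °C, closed flask
Reagents that add atoms: iodomethane, CI
Why: The 7-OH is conjugated through C4a with the lactone enoate and is clearly the more acidic hydroxyl, so the weak base ionises only O7 and the Williamson ether synthesis (SN2 on MeI) stops at the 7-mono-ether, as in the selective para-O-alkylation of 3,4-dihydroxybenzaldehyde.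

**Step 2**
Reactants: 3 phloroglucinol; 4 ethyl propiolate
Product: 6 5,7-dihydroxycoumarin, via ethyl (Z)-2,4,6-trihydroxycinnamate 5 (not isolated)
Conditions: ZnCl2 (1.0 equiv), neat, 100 °C, 1.5 h; then 1 M HCl
Reagents that add atoms: none
Why: This is the propiolate variant of the Pechmann coumarin synthesis (Lewis acid hydroarylation of the alkyne by the very electron-rich arene, then lactonisation of the cis-cinnamate), and the threefold symmetry of 3 allows only one product.

**Step 3**
Reactants: 6 5,7-dihydroxycoumarin
Product: 7 5-hydroxy-2-oxo-8-(phenyliodonio)-2H-chromen-7-olate (inner salt)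
Conditions: PhI(OAc)2 (1.0 equiv), Na2CO3 (1.0 equiv), MeOH, 0 °C, 1 h; H2O, filter, wash with Et2O, dry cold in the dark
Reagents that add atoms: (diacetoxyiodo)benzene, CC(=O)OI(OC(C)=O)c1ccccc1
Why: This is the known iodonium ylide (zwitterion) formation from acidic phenols and 1,3-dicarbonyl-type carbons with a trivalent iodine reagent; C8 (ortho to the 7-oxide, para to 5-OH) is expected to be the most nucleophilic carbon, being the main site of Friedel–Crafts acylation in 5,7-dihydroxycoumarins, and the all-meta oxygen pattern blocks oxidation to a quinone.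

**Step 4**
Reactants: 7 5-hydroxy-2-oxo-8-(phenyliodonio)-2H-chromen-7-olate; 2 8-hydroxy-7-methoxycoumarin
Product: 8 5,7-dihydroxy-8-[(7-methoxy-2-oxo-2H-chromen-8-yl)oxy]-2H-chromen-2-one (target)
Conditions: Rh2(OAc)4 (2 mol %), 2 (2.0 equiv, excess recovered), 4 Å MS, CH2Cl2–MeCN (4:1), 35 °C, 7 added in portions
Reagents that add atoms: none
Why: Proposed new method: Rh2(OAc)4 attacks the ylidic C8 of 7 and expels PhI to give an electrophilic rhodium quinoid carbenoid (C7 in its carbonyl form), the 8-OH of 2 (not conjugated with its lactone, hence the most nucleophilic hydroxyl present) adds to C8 to give an oxonium ylide, and a proton shift to O7 re-aromatises ring B and frees the catalyst, so the C–O bond forms by attack on a planar carbene carbon rather than by reductive elimination at a crowded metal, which should make an ether with four ortho substituents reachable; 7 is too weakly basic to be protonated by 2, which shuts off phenyl transfer by ligand coupling, and 35 °C lies well below the temperature of the thermal iodine-to-oxygen phenyl shift; the closest known reaction types are the rhodium-catalysed O–H insertions of beta-dicarbonyl phenyliodonium ylides and of quinone diazides into alcohols, and to my knowledge neither has been shown for an aromatic iodonium phenolate or a hindered phenol partner.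

**Compound list**
1 | daphnetin (7,8-dihydroxy-2H-chromen-2-one) | Oc1ccc2ccc(=O)oc2c1O | starting material
2 | 8-hydroxy-7-methoxy-2H-chromen-2-one | COc1ccc2ccc(=O)oc2c1O | intermediate
3 | phloroglucinol (benzene-1,3,5-triol) | Oc1cc(O)cc(O)c1 | starting material
4 | ethyl propiolate | C#CC(=O)OCC | starting material
5 | ethyl (Z)-2,4,6-trihydroxycinnamate | CCOC(=O)/C=C\c1c(O)cc(O)cc1O | intermediate
6 | 5,7-dihydroxy-2H-chromen-2-one | Oc1cc(O)c2ccc(=O)oc2c1 | intermediate
7 | 5-hydroxy-2-oxo-8-(phenyliodonio)-2H-chromen-7-olate | [O-]c1cc(O)c2ccc(=O)oc2c1[I+]c1ccccc1 | intermediate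
8 | 5,7-dihydroxy-8-[(7-methoxy-2-oxo-2H-chromen-8-yl)oxy]-2H-chromen-2-one | COc1ccc2ccc(=O)oc2c1Oc1c(O)cc(O)c2ccc(=O)oc12 | target

**Step count**
Total step count: 4. Longest linear sequence: 3 (3 → 6 → 7 → 8).

**The three steps most likely to fail**

(a) Step 4, the proposed O–H insertion.
- Risks: the carbenoid may not form from an aromatic zwitterion. It may insert into the 5-OH or 7-OH of product 8 or into traces of water. Phenyl migration to O7 may compete.
- Fallback, known chemistry only, setting out from 6 and 2 and coming back at 8. Compound 6 is benzylated (BnBr, K2CO3, DMF) to 5,7-bis(benzyloxy)coumarin F1.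
- F1 is iodinated at the less hindered C8 (NIS, cat. TFA, MeCN) to 5,7-bis(benzyloxy)-8-iodocoumarin F2.
- F2 is joined to 2 by an Ullmann ether synthesis for hindered partners (CuI 10 mol %, picolinic acid 20 mol %, K3PO4, DMSO, 90 °C). This gives 5,7-bis(benzyloxy)-8-[(7-methoxy-2-oxo-2H-chromen-8-yl)oxy]coumarin F3.
- F3 is debenzylated with BCl3 and pentamethylbenzene in CH2Cl2 at −78 °C to give 8. These conditions spare the methyl ether and both enoates.

(b) Step 3, the iodonylation.
- Risks: attack at C6 instead of C8, or a zwitterion that cannot be isolated pure. The regiochemistry is checked by HMBC before going on.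
- Fallback, setting out from 6 and coming back at 7, uses steric control on the bis-ether instead of the free phenolate. Compound 6 is protected (MOMCl, iPr2NEt, CH2Cl2) as 5,7-bis(methoxymethoxy)coumarin F4.
- F4 reacts with PhI(OH)OTs in CF3CH2OH at rt by electrophilic aromatic substitution. C6 is flanked by two acetal ethers, whereas C8 has only one such neighbour and the tied-back ring oxygen.
- The product is [5,7-bis(methoxymethoxy)-2-oxo-2H-chromen-8-yl](phenyl)iodonium tosylate F5.
- Catalytic TsOH in MeOH at 50 °C removes the acetals to give (5,7-dihydroxy-2-oxo-2H-chromen-8-yl)(phenyl)iodonium tosylate F6. Aqueous NaHCO3 then precipitates 7.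

(c) Step 1, the selective methylation.
- Risks: dimethylation, or some 8-O-methyl isomer that is hard to separate.
- Fallback, setting out from 1 and coming back at 2, reverses the logic. Compound 1 is methylated exhaustively (excess MeI, K2CO3, acetone, reflux) to 7,8-dimethoxycoumarin F7.
- BCl3 (1.1 equiv, CH2Cl2, −20 to 0 °C) should then cleave only the 8-methoxy group to give 2. That group is the central, twisted and most Lewis basic one of the three contiguous oxygens. This is the known selective cleavage of the middle ether in 1,2,3-trioxygenated arenes.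

**Further compounds**
F1 | step 4 | 5,7-bis(benzyloxy)-2H-chromen-2-one | c1ccccc1COc1cc(OCc2ccccc2)c2ccc(=O)oc2c1
F2 | step 4 | 5,7-bis(benzyloxy)-8-iodo-2H-chromen-2-one | c1ccccc1COc1cc(OCc2ccccc2)c2ccc(=O)oc2c1I
F3 | step 4 | 5,7-bis(benzyloxy)-8-[(7-methoxy-2-oxo-2H-chromen-8-yl)oxy]-2H-chromen-2-one | COc1ccc2ccc(=O)oc2c1Oc1c(OCc2ccccc2)cc(OCc2ccccc2)c2ccc(=O)oc12
F4 | step 3 | 5,7-bis(methoxymethoxy)-2H-chromen-2-one | COCOc1cc(OCOC)c2ccc(=O)oc2c1
F5 | step 3 | [5,7-bis(methoxymethoxy)-2-oxo-2H-chromen-8-yl](phenyl)iodonium 4-methylbenzenesulfonate | COCOc1cc(OCOC)c2ccc(=O)oc2c1[I+]c1ccccc1.Cc1ccc(cc1)S(=O)(=O)[O-]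
F6 | step 3 | (5,7-dihydroxy-2-oxo-2H-chromen-8-yl)(phenyl)iodonium 4-methylbenzenesulfonate | Oc1cc(O)c2ccc(=O)oc2c1[I+]c1ccccc1.Cc1ccc(cc1)S(=O)(=O)[O-]
F7 | step 1 | 7,8-dimethoxy-2H-chromen-2-one | COc1ccc2ccc(=O)oc2c1OC
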